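**Retrosynthetic overview**
1. Target ⇒ C6 benzyloxymethyl ether ⇒ oxa-Michael opening of the C9–O bond ⇒ Δ8-7-ketone carrying a (13R)-13-hydroxy-15,16-lactone; the lactone (C13–C14–C15–O–C16) is closed before the oxolane (O–C9–C11–C12–C13), which is closed last.
2. Δ8-7-ketone ⇒ 1,3-oxidative transposition of a C9 tertiary allylic alcohol ⇒ C9 ketone + alkyllithium C11–C16, whose C13 is set by Sharpless epoxidation.
3. The plan rests on ring B (C5–C10): oxygen at C6 and C9 in a 1,4 relation and methyl groups at C8 and C10 are the pattern of 2,6-dimethyl-1,4-benzoquinone, and the C5–C10 bond is shared with ring A (C1–C5, C10; C3 oxygen beside the C4 gem-dimethyl group).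
4. Ring B is therefore bought as the quinone and ring A is closed onto it by an enantioselective Diels–Alder reaction with 4-methyl-3-silyloxypenta-1,3-diene (bonds C1–C10 and C4–C5); the C9 carbonyl later takes C11 and relays its oxidation level to C7.
5. Order of ring formation: ring B (quinone) → ring A (cycloaddition) → lactone → oxolane.

Key step: step 3

Remark: labdane numbering is used for all decalin compounds; β is the face of the C10 methyl group.
Assumption: the (R)-oxazaborolidinium ion is taken to expose the quinone face that leads to the (5R,10S) adduct; the (S)-catalyst is equally available if the sense is the reverse.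

**Route**

Step 1
Reactants: 1 4-methylpent-1-en-3-ol
Product: 2 4-methylpent-1-en-3-one
Conditions: MnO2 (activated, 10 equiv), CH2Cl2, rt
Reagents that add atoms: none
Why: Allylic alcohol oxidation with MnO2 is selective for the allylic carbinol and should give the volatile vinyl ketone without touching the alkene, the product being carried on as a distilled solution.

Step 2
Reactants: 2 4-methylpent-1-en-3-one
Product: 3 4-methyl-3-(triisopropylsilyloxy)penta-1,3-diene
Conditions: TIPSOTf, Et3N, Et2O, 0 °C → rt
Reagents that add atoms: triisopropylsilyl triflate, CC(C)[Si](C(C)C)(C(C)C)OS(=O)(=O)C(F)(F)F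
Why: Soft enolisation with O-silylation (silyl enol ether formation) can remove only the isopropyl methine hydrogen, so the single cross-conjugated 2-silyloxydiene should form, and the TIPS group is chosen because it survives the acidic catalyst of step 3.

Step 3
Reactants: 3 4-methyl-3-(triisopropylsilyloxy)penta-1,3-diene, 4 2,6-dimethyl-1,4-benzoquinone
Product: 5 cis-fused silyl enol ether enedione (5R,10S)
Conditions: (R)-tetrahydro-1-(2-methylphenyl)-3,3-diphenyl-1H,3H-pyrrolo[1,2-c][1,3,2]oxazaborole (20 mol%), Tf2NH (18 mol%), CH2Cl2, −78 → −20 °C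
Reagents that add atoms: none
Why: The s-cis diene adds in a concerted but asynchronous endo [4+2] cycloaddition to one methyl-bearing double bond of the quinone, which is held on boron through its unhindered C6 carbonyl oxygen with a C5–H···O contact; the closest known reaction type is the oxazaborolidinium-catalysed Diels–Alder reaction of benzoquinones with 2-silyloxydienes. Ring A is closed in an intermolecular six-membered [4+2] mode, C1–C10 and C4–C5 both being formed in this step. C10 and C5 arise cis from suprafacial addition to the quinone double bond, and their absolute configuration is set by the catalyst, whose aryl group shields one face of the bound C5=C10 bond. The step needs regio- and facial selectivity: the fully substituted CMe2 terminus can bond only to the hydrogen-bearing C5, while the CH2 terminus, whose coefficient is raised by the two terminal methyl groups, meets C10, the carbon β to the boron-bound C6 carbonyl. The free quinone prefers the same orientation, because its C9 carbonyl, flanked by both methyl-bearing carbons, is the more electron-poor and activates C5 toward the enol ether carbon. The Z-methyl group of the diene slows the reaction, hence the cationic Lewis acid and the acid-stable TIPS ether.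

Step 4
Reactants: 5 cis-fused silyl enol ether enedione
Product: 6 bis(silyl) dienol ether dienone (10S)
Conditions: TBSOTf, Et3N, CH2Cl2, −78 → 0 °C
Reagents that add atoms: tert-butyldimethylsilyl triflate, CC(C)(C)[Si](C)(C)OS(=O)(=O)C(F)(F)F
Why: Soft enolisation (silyl triflate and amine) removes the convex-face C5–H, the only proton α to a carbonyl since C9 has none, giving the linear silyl dienol ether that masks C6, leaves C9 as the only electrophilic carbonyl and makes C5 trigonal for the protonation of step 12.

Step 5
Reactants: 7 pent-4-enal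
Product: 8 2-methylidenepent-4-enal
Conditions: 37% aq. CH2O, pyrrolidine (10 mol%), propionic acid (10 mol%), i-PrOH, 45 °C
Reagents that add atoms: formaldehyde, C=O
Why: Amine-catalysed α-methylenation of the aldehyde (Mannich condensation and elimination through the enamine) installs the 1,1-disubstituted alkene without involving the remote vinyl group.

Step 6
Reactants: 8 2-methylidenepent-4-enal
Product: 9 2-methylidenepent-4-en-1-ol
Conditions: NaBH4, CeCl3·7H2O, MeOH, 0 °C
Reagents that add atoms: none
Why: Luche reduction should give clean 1,2-reduction of the α-substituted acrolein to the 2-substituted allylic alcohol needed for the directed epoxidation.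

Step 7
Reactants: 9 2-methylidenepent-4-en-1-ol
Product: 10 (R)-[2-(prop-2-en-1-yl)oxiran-2-yl]methanol
Conditions: Ti(OiPr)4 (10 mol%), D-(−)-diethyl tartrate (12 mol%), t-BuOOH, 4 Å MS, CH2Cl2, −20 °C
Reagents that add atoms: tert-butyl hydroperoxide, CC(C)(C)OO
Why: Sharpless asymmetric epoxidation is directed by the hydroxyl group to the allylic double bond only, and the tartrate selects the face so that the quaternary carbon that becomes C13 is set as (R), D-tartrate being the antipode of the ester that leads to (S)-2-substituted glycidols.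

Step 8
Reactants: 10 (R)-[2-(prop-2-en-1-yl)oxiran-2-yl]methanol
Product: 12 (S)-3-(hydroxymethyl)hex-5-ene-1,3-diol, via silyl diol 11 (not isolated)
Conditions: (i-PrO)Me2SiCH2MgCl (3 equiv), CuI (10 mol%), THF, −20 → 0 °C; then 30% H2O2, KF, KHCO3, MeOH–THF, rt
Reagents that add atoms: (isopropoxydimethylsilyl)methylmagnesium chloride, CC(C)O[Si](C)(C)C[Mg]Cl; hydrogen peroxide, OO
Why: Copper-catalysed opening of the 2,2-disubstituted epoxide at its CH2 carbon by the silylmethyl Grignard reagent (a hydroxymethyl anion equivalent), followed by Tamao–Fleming oxidation, adds C11 as CH2OH with the C13–O bond retained, and a Payne rearrangement of 10 would be degenerate and cannot erode the configuration.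

Step 9
Reactants: 12 (S)-3-(hydroxymethyl)hex-5-ene-1,3-diol
Product: 13 2-[(4S)-2,2-dimethyl-4-(prop-2-en-1-yl)-1,3-dioxolan-4-yl]ethan-1-ol
Conditions: 2,2-dimethoxypropane, PPTS (cat.), acetone, rt
Reagents that add atoms: 2,2-dimethoxypropane, COC(C)(C)OC
Why: Acetonide formation under equilibrating acid catalysis takes the 1,2-diol as the five-membered dioxolane, because the alternative 1,3-dioxane would carry a syn-axial methyl/alkyl clash, and so leaves the primary C11 hydroxyl free.

Step 10
Reactants: 13 2-[(4S)-2,2-dimethyl-4-(prop-2-en-1-yl)-1,3-dioxolan-4-yl]ethan-1-ol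
Product: 14 (4S)-4-(2-iodoethyl)-2,2-dimethyl-4-(prop-2-en-1-yl)-1,3-dioxolane
Conditions: I2, PPh3, imidazole, CH2Cl2, 0 °C → rt
Reagents that add atoms: iodine, II
Why: Appel-type iodination converts the unhindered primary alcohol into the iodide under neutral conditions that leave the acetonide and the alkene intact.

Step 11
Reactants: 14 (4S)-4-(2-iodoethyl)-2,2-dimethyl-4-(prop-2-en-1-yl)-1,3-dioxolane, 6 bis(silyl) dienol ether dienone
Product: 16 C9 tertiary alcohol of the bis(silyl) dienol ether, via alkyllithium 15 (not isolated)
Conditions: t-BuLi (2 equiv per 14), Et2O–pentane, −78 °C; then 6, THF, −78 → −40 °C; aq. NH4Cl (pH 7)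
Reagents that add atoms: none
Why: Iodine–lithium exchange gives the primary alkyllithium, kept at −78 °C where the 5-hexenyllithium does not cyclise, which adds 1,2 to the C9 carbonyl of the non-enolisable dienone as organolithiums do with 2,6,6-trisubstituted cyclohexenones; attack anti to the C10 methyl should give the 9β-alcohol, but either C9 epimer serves because C9 becomes trigonal in step 16.

Step 12
Reactants: 16 C9 tertiary alcohol of the bis(silyl) dienol ether
Product: 17 trans-fused 3,6-diketo-9-hydroxy enone
Conditions: TBAF, AcOH, THF, −78 → 0 °C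
Reagents that add atoms: none
Why: Fluoride cleaves both silyl enol ethers, and the C6 enolate should be protonated at C5 on the α face, anti to the axial C10 methyl and the 4β-methyl (the face on which electrophiles add to Δ5 olefins of 10-methyl decalins), which sets the trans ring fusion under kinetic control; the ketone is reduced at once so that C5 cannot equilibrate.

Step 13
Reactants: 17 trans-fused 3,6-diketo-9-hydroxy enone
Product: 18 3β,6β,9β-triol
Conditions: NaBH4, CeCl3·7H2O, MeOH, −78 → 0 °C
Reagents that add atoms: none
Why: In this Luche reduction hydride should add 1,2 to the C6 enone from the α face, because the β face is closed by the syn-axial C10 and 4β methyl groups, giving the axial 6β-alcohol and locking C5, and should add axially to the C3 ketone to give the equatorial 3β-alcohol.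

Step 14
Reactants: 18 3β,6β,9β-triol
Product: 19 3β-acetate 6β,9β-diol
Conditions: Ac2O (1.2 equiv), pyridine, DMAP (cat.), CH2Cl2, 0 °C
Reagents that add atoms: acetic anhydride, CC(=O)OC(C)=O
Why: Selective esterification should acylate only the equatorial secondary 3β-hydroxyl, the axial 6β-hydroxyl (syn-axial to two methyl groups) and the tertiary C9 hydroxyl being far slower.

Step 15
Reactants: 19 3β-acetate 6β,9β-diol
Product: 20 6β-benzyloxymethyl ether
Conditions: BnOCH2Cl, i-Pr2NEt, Bu4NI (cat.), ClCH2CH2Cl, 50 °C
Reagents that add atoms: benzyl chloromethyl ether, ClCOCc1ccccc1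
Why: Alkoxymethylation with the reactive α-chloro ether (Williamson-type, iodide catalysis) protects the secondary 6β-hydroxyl, which must not be oxidised in step 16, while the tertiary C9 hydroxyl beside the quaternary C10 reacts much more slowly.

Step 16
Reactants: 20 6β-benzyloxymethyl ether
Product: 21 Δ8-7-ketone
Conditions: pyridinium chlorochromate (C5H5NH)[CrO3Cl], NaOAc, 4 Å MS, CH2Cl2, rt
Reagents that add atoms: pyridinium chlorochromate, [O-][Cr](=O)(=O)Cl.c1cc[nH+]cc1
Why: In the Babler–Dauben oxidative 1,3-transposition the chromate ester of the tertiary allylic alcohol shifts to C7 by a [3,3] process and is oxidised there, which delivers the C7 ketone conjugated with the tetrasubstituted C8=C9 bond and erases the C9 stereocentre.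

Step 17
Reactants: 21 Δ8-7-ketone
Product: 22 C15 aldehyde
Conditions: OsO4 (2 mol%), NaIO4, 2,6-lutidine, dioxane–H2O, rt
Reagents that add atoms: sodium periodate, [Na+].[O-]I(=O)(=O)=O (terminal oxidant; the oxygen is delivered through catalytic OsO4, O=[Os](=O)(=O)=O)
Why: In the Lemieux–Johnson cleavage catalytic OsO4 dihydroxylates only the monosubstituted terminal alkene, the tetrasubstituted electron-poor enone double bond being inert, and NaIO4 cleaves the diol to the aldehyde.

Step 18
Reactants: 22 C15 aldehyde
Product: 23 C15 carboxylic acid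
Conditions: NaClO2, NaH2PO4, 2-methylbut-2-ene, t-BuOH–H2O, 0 °C → rt
Reagents that add atoms: sodium chlorite, [Na+].[O-]Cl=O
Why: Pinnick oxidation converts the aldehyde into the acid under buffered conditions that do not enolise the α-alkoxy ketone, with 2-methylbut-2-ene scavenging hypochlorite.

Step 19
Reactants: 23 C15 carboxylic acid
Product: 25 (13R)-13-hydroxy-15,16-lactone enone, via dihydroxy acid 24 (not isolated)
Conditions: AcOH–H2O (4:1), 45 °C; toluene azeotrope
Reagents that add atoms: none
Why: Acid hydrolysis of the acetonide frees the C13 and C16 hydroxyls and the γ-hydroxy acid should lactonise spontaneously through the primary C16 hydroxyl, which also removes the competing primary alcohol before the conjugate addition.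

Step 20
Reactants: 25 (13R)-13-hydroxy-15,16-lactone enone
Product: 26 6-O-benzyloxymethyl ether of the target
Conditions: camphorsulfonic acid (20 mol%), CH2Cl2, rt
Reagents that add atoms: none
Why: Acid-catalysed intramolecular oxa-Michael addition (5-exo-trig) of the tertiary C13 hydroxyl to C9 closes the oxolane; attack on the α face, axial and anti to the C10 methyl, gives the 9α-oxygen with C11 equatorial, the enol is protonated to the equatorial 8α-methyl ketone (also the thermodynamic epimer of this reversible step), and C13 is untouched.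

Step 21
Reactants: 26 6-O-benzyloxymethyl ether of the target
Product: 27 CNP0325396.1
Conditions: H2 (1 atm), Pd(OH)2/C, EtOAc, rt
Reagents that add atoms: none
Why: Hydrogenolysis of the benzyloxymethyl ether (the hemiformal loses formaldehyde) frees the 6β-hydroxyl under neutral conditions that leave the acetate, the lactone, the β-alkoxy ketone and the epimerisable C6 and C8 centres untouched.

**Compound list**
1 | 4-methylpent-1-en-3-ol (racemic) | C=CC(O)C(C)C | starting material
2 | 4-methylpent-1-en-3-one | C=CC(=O)C(C)C | intermediate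
3 | 4-methyl-3-(triisopropylsilyloxy)penta-1,3-diene | C=CC(O[Si](C(C)C)(C(C)C)C(C)C)=C(C)C | intermediate
4 | 2,6-dimethyl-1,4-benzoquinone | CC1=CC(=O)C=C(C)C1=O | starting material
5 | cis-fused adduct: ring A with C2=C3(OTIPS) and C4 gem-dimethyl, ring B with C6 ketone, C7=C8(CH3) and C9 ketone, 5β-H, 10β-CH3, (5R,10S) | CC(C)[Si](C(C)C)(C(C)C)OC1=CC[C@@]2(C)[C@H](C(=O)C=C(C)C2=O)C1(C)C | intermediate
6 | bis(silyl) dienol ether dienone: as 5 but ring B is C5=C6(OTBS)–C7=C8(CH3)–C9=O, (10S) | CC(C)[Si](C(C)C)(C(C)C)OC1=CC[C@@]2(C)C(=C(O[Si](C)(C)C(C)(C)C)C=C(C)C2=O)C1(C)C | intermediate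
7 | pent-4-enal | C=CCCC=O | starting material
8 | 2-methylidenepent-4-enal | C=CCC(=C)C=O | intermediate
9 | 2-methylidenepent-4-en-1-ol | C=CCC(=C)CO | intermediate
10 | (R)-[2-(prop-2-en-1-yl)oxiran-2-yl]methanol | C=CC[C@@]1(CO)CO1 | intermediate
11 | (S)-2-allyl-4-[isopropoxy(dimethyl)silyl]butane-1,2-diol | CC(C)O[Si](C)(C)CC[C@@](CC=C)(CO)O | intermediate
12 | (S)-3-(hydroxymethyl)hex-5-ene-1,3-diol | OCC[C@@](CC=C)(CO)O | intermediate
13 | 2-[(4S)-2,2-dimethyl-4-(prop-2-en-1-yl)-1,3-dioxolan-4-yl]ethan-1-ol | OCC[C@@](CC=C)(CO1)OC1(C)C | intermediate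
14 | (4S)-4-(2-iodoethyl)-2,2-dimethyl-4-(prop-2-en-1-yl)-1,3-dioxolane | ICC[C@@](CC=C)(CO1)OC1(C)C | intermediate
15 | 2-[(4R)-2,2-dimethyl-4-(prop-2-en-1-yl)-1,3-dioxolan-4-yl]ethyllithium | [Li]CC[C@@](CC=C)(CO1)OC1(C)C | intermediate
16 | tertiary alcohol: 6 with C9 as C(OH)(CH2CH2–dioxolanyl), 9β-OH, side chain 9α, dioxolane carbon (C13) spatially as in 14 (descriptor now R), (9S,10S) | CC(C)[Si](C(C)C)(C(C)C)OC1=CC[C@@]2(C)C(=C(O[Si](C)(C)C(C)(C)C)C=C(C)[C@@]2(O)CC[C@@](CC=C)(CO3)OC3(C)C)C1(C)C | intermediate
17 | trans-fused diketo alcohol: C3 ketone, C6 ketone conjugated with C7=C8(CH3), 9β-OH, 9α-side chain (acetonide, allyl), 5α-H, 10β-CH3, 13R | O=C1CC[C@@]2(C)[C@@H](C(=O)C=C(C)[C@@]2(O)CC[C@@](CC=C)(CO3)OC3(C)C)C1(C)C | intermediate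
18 | triol: 17 with 3β-OH and 6β-OH in place of the two ketones | O[C@H]1CC[C@@]2(C)[C@@H]([C@H](O)C=C(C)[C@@]2(O)CC[C@@](CC=C)(CO3)OC3(C)C)C1(C)C | intermediate
19 | 3β-acetate of 18 | CC(=O)O[C@H]1CC[C@@]2(C)[C@@H]([C@H](O)C=C(C)[C@@]2(O)CC[C@@](CC=C)(CO3)OC3(C)C)C1(C)C | intermediate
20 | 6β-benzyloxymethyl ether of 19 | CC(=O)O[C@H]1CC[C@@]2(C)[C@@H]([C@H](OCOCc4ccccc4)C=C(C)[C@@]2(O)CC[C@@](CC=C)(CO3)OC3(C)C)C1(C)C | intermediate
21 | Δ8-7-ketone: 3β-OAc, 6β-OBOM, C7 ketone, C8(CH3)=C9, C9 side chain CH2CH2–C13(acetonide)(allyl), 5α-H, 10β-CH3, 13R | CC(=O)O[C@H]1CC[C@@]2(C)[C@@H]([C@H](OCOCc4ccccc4)C(=O)C(C)=C2CC[C@@](CC=C)(CO3)OC3(C)C)C1(C)C | intermediate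
22 | aldehyde: 21 with CH2CHO (C14–C15) in place of allyl | CC(=O)O[C@H]1CC[C@@]2(C)[C@@H]([C@H](OCOCc4ccccc4)C(=O)C(C)=C2CC[C@@](CC=O)(CO3)OC3(C)C)C1(C)C | intermediate
23 | acid: 21 with CH2CO2H (C14–C15) in place of allyl | CC(=O)O[C@H]1CC[C@@]2(C)[C@@H]([C@H](OCOCc4ccccc4)C(=O)C(C)=C2CC[C@@](CC(=O)O)(CO3)OC3(C)C)C1(C)C | intermediate
24 | dihydroxy acid: 23 with free 13-OH and 16-OH | CC(=O)O[C@H]1CC[C@@]2(C)[C@@H]([C@H](OCOCc4ccccc4)C(=O)C(C)=C2CC[C@@](CC(=O)O)(CO)O)C1(C)C | intermediate
25 | (13R)-3β-acetoxy-6β-(benzyloxymethoxy)-13-hydroxy-7-oxolabd-8-en-15,16-olide (C15 carbonyl, C16–O) | CC(=O)O[C@H]1CC[C@@]2(C)[C@@H]([C@H](OCOCc4ccccc4)C(=O)C(C)=C2CC[C@]3(O)COC(=O)C3)C1(C)C | intermediate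
26 | 6-O-benzyloxymethyl ether of the target (9α,13R-epoxide, 8α-CH3) | CC(=O)O[C@H]1CC[C@@]2(C)[C@@H]([C@H](OCOCc4ccccc4)C(=O)[C@@H](C)[C@]23CC[C@@]2(COC(=O)C2)O3)C1(C)C | intermediate
27 | CNP0325396.1: (3S,5S,6S,8S,9R,10S,13R)-3-acetoxy-6-hydroxy-7-oxo-9,13-epoxylabdan-15,16-olide | CC(=O)O[C@H]1CC[C@@]2(C)[C@@H]([C@H](O)C(=O)[C@@H](C)[C@]23CC[C@@]2(COC(=O)C2)O3)C1(C)C | target

**Step count and risks**
Total steps: 21. Longest linear sequence: 17 (steps 5–21, from pent-4-enal); the decalin branch from 1 is 15 steps.

Most likely to fail:

Step 3. The catalyst bound at the C6 carbonyl makes C10 the electrophilic carbon. The hindered diene may then answer by a stepwise Mukaiyama–Michael addition, by the reversed orientation, or so slowly that the enol ether is cleaved first, and regiochemical or enantiomeric purity would fall. Fallback, from 3 and 4: the cycloaddition is run without catalyst at about 13 kbar in CH2Cl2 at rt (or neat at 80 °C), where the electronic bias of the free quinone and the steric demand agree. It should give the racemic cis adduct, that is 5 together with its enantiomer, the (5S,10R) adduct F1. The antipodes are separated by preparative chromatography on a chiral stationary phase and the route is rejoined at 5.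

Step 20. The conjugate addition is reversible: the equilibrium may not lie far enough on the closed side for this tetrasubstituted enone beside the quaternary C10, and prolonged acid may dehydrate the tertiary C13 alcohol to the butenolide or epimerise C6 through the C6–C7 enol. Fallback, from 25: with TMSOTf and 2,6-lutidine in CH2Cl2 at −78 → −40 °C the enone is activated as its O-silyl oxocarbenium ion, the C13 oxygen adds to C9, and the adduct is trapped irreversibly as the C7 trimethylsilyl enol ether of the spirocycle F2. Buffered fluoride (TBAF, AcOH, THF, −40 °C) then protonates C8 axially on the β face to give 26, where the route is rejoined.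

Step 12. Facial selectivity in the protonation at C5 may be poor, or the ketone may equilibrate before it is reduced, giving the cis-fused 5β-H epimer of 17 F3; the thermodynamic preference between cis- and trans-fused 6-ketones of 4,4,10-trimethyl decalins is small and cannot be relied on. Fallback, from the mixture of 17 and F3: kinetic protonation is replaced by equilibration with recycling. F3 is epimerised through the C6 enolate with DBU in toluene, 17 is separated by chromatography and reduced at once as in step 13, and recovered F3 is resubmitted; the route is rejoined at 17.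

Further compounds
F1 | step 3 | (5S,10R) enantiomer of adduct 5 | CC(C)[Si](C(C)C)(C(C)C)OC1=CC[C@]2(C)[C@@H](C(=O)C=C(C)C2=O)C1(C)C
F2 | step 20 | C7 trimethylsilyl enol ether of spirocycle 26 | CC(=O)O[C@H]1CC[C@@]2(C)[C@@H]([C@H](OCOCc4ccccc4)C(O[Si](C)(C)C)=C(C)[C@]23CC[C@@]2(COC(=O)C2)O3)C1(C)C
F3 | step 12 | cis-fused 5β-H epimer of 17 | O=C1CC[C@@]2(C)[C@H](C(=O)C=C(C)[C@@]2(O)CC[C@@](CC=C)(CO3)OC3(C)C)C1(C)C
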